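**Plan**

Retrosynthesis, in order: the enol-ether O–CH3 bond at C5 of the dienone; reconnection of the benzylic CH2 to that C5 oxygen (a temporary dihydrofuran ring); the C4–OCH3 bond (oxidative dearomatization); the allyl–C2 bond (Claisen); the ArCH2–CH(CH3) bond (carbene C–H insertion); the ArCH2–O ether bond (Mitsunobu).
Forward: the vanillyl unit is tethered through the C5 oxygen to an acetophenone; carbene insertion joins ArCH to CH(CH3) and closes the dihydrofuran ring; the allyl group is moved from oxygen to carbon; oxidative dearomatization makes the cyclohexadienone ring; the dihydrofuran ring is opened through a quinone methide and the freed enol is methylated.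
Enabling feature: the oxygen on C5 of the six-membered ring is ortho to C4, which carries the side chain, so a benzyl ether on it holds the vanillyl C–H bonds 1,5 to side-chain C2 and insertion closes a five-membered ring (O, ArCH, CH(CH3), C4, C5); the free para hydroxyl of the guaiacyl ring later allows this ring to be cut.
Stereochemistry: side-chain C2 (R) comes from the chiral dirhodium catalyst in the insertion; quaternary C4 (R) comes from methanol adding anti to the cis methyl and aryl groups of the temporary ring; the ArCH stereocentre is a helper and is erased on ring opening.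

Key step: step 6

The enantiomer of Rh2(PTAD)4 in step 6 is chosen to deliver the (2R,3S) series drawn below.

**Route**

Step 1
Reactants: 1 vanillin (4-hydroxy-3-methoxybenzaldehyde)
Product: 2 3-methoxy-4-[(triisopropylsilyl)oxy]benzaldehyde
Conditions: TIPSCl, imidazole, DMF, 23 °C
Reagents that add atoms: chlorotriisopropylsilane, CC(C)[Si](Cl)(C(C)C)C(C)C
Why: O-silylation of the phenol masks it against hydrazine and the later oxidant, and the bulky silyl ether is kept until fluoride releases the phenoxide in step 9.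

Step 2
Reactants: 2 3-methoxy-4-[(triisopropylsilyl)oxy]benzaldehyde
Product: 3 {3-methoxy-4-[(triisopropylsilyl)oxy]phenyl}methanol
Conditions: NaBH4, MeOH, 0 °C
Reagents that add atoms: none
Why: borohydride reduction of the aldehyde gives the primary benzylic alcohol needed for the ether tether, and the aryl silyl ether is inert to it.

Step 3
Reactants: 4 1-(2,4-dihydroxyphenyl)ethan-1-one, 5 3-bromoprop-1-ene (allyl bromide)
Product: 6 1-[2-hydroxy-4-(prop-2-en-1-yloxy)phenyl]ethan-1-one
Conditions: K2CO3, acetone, 56 °C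
Reagents that add atoms: none
Why: Williamson etherification should occur at the 4-hydroxyl only, because the 2-hydroxyl is held in a hydrogen bond to the ketone; the allyl ether is a protecting group now and the source of the C-allyl group later.

Step 4
Reactants: 6 1-[2-hydroxy-4-(prop-2-en-1-yloxy)phenyl]ethan-1-one, 3 {3-methoxy-4-[(triisopropylsilyl)oxy]phenyl}methanol
Product: 7 1-[2-({3-methoxy-4-[(triisopropylsilyl)oxy]phenyl}methoxy)-4-(prop-2-en-1-yloxy)phenyl]ethan-1-one
Conditions: PPh3, DIAD, THF, 0 to 23 °C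
Reagents that add atoms: none
Why: Mitsunobu etherification of the remaining ortho phenol with the primary benzylic alcohol under neutral conditions installs the tether that holds the vanillyl CH2 next to the ketone carbon.

Step 5
Reactants: 7 1-[2-({3-methoxy-4-[(triisopropylsilyl)oxy]phenyl}methoxy)-4-(prop-2-en-1-yloxy)phenyl]ethan-1-one
Product: 8 (E)-hydrazone of ketone 7, (1E)-1-[2-({3-methoxy-4-[(triisopropylsilyl)oxy]phenyl}methoxy)-4-(prop-2-en-1-yloxy)phenyl]ethan-1-one hydrazone
Conditions: N2H4·H2O (excess), AcOH (cat.), EtOH, 80 °C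
Reagents that add atoms: hydrazine, NN
Why: hydrazone condensation of the aryl methyl ketone, with excess hydrazine to suppress azine formation, provides the precursor of the diazoalkane.

Step 6
Reactants: 8 (E)-hydrazone of ketone 7
Product: 10 (2R,3S)-2-{3-methoxy-4-[(triisopropylsilyl)oxy]phenyl}-3-methyl-6-(prop-2-en-1-yloxy)-2,3-dihydro-1-benzofuran (cis), via diazoalkane 9 (not isolated)
Conditions: MnO2, CH2Cl2, 0 °C; filter; then Rh2(PTAD)4 (1 mol %, the enantiomer that leads to the 2R,3S series), CH2Cl2, −20 to 0 °C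
Reagents that add atoms: none
Why: MnO2 dehydrogenates the hydrazone to the aryl methyl diazoalkane 9, and Rh2(PTAD)4, the dirhodium tetrakis[(1-adamantyl)(N-phthalimido)acetate] complex of divalent rhodium, expels N2 from it to give a donor/donor rhodium carbene at the future side-chain CH(CH3) carbon, which inserts in a concerted, hydride-transfer-like three-centre transition state into a benzylic C–H bond of the vanillyl CH2 held five atoms away by the ether oxygen. The closest known reaction type is the enantioselective intramolecular C–H insertion of donor/donor dirhodium carbenes into benzylic ether C–H bonds, which gives 2,3-disubstituted 2,3-dihydrobenzofurans. The five-membered dihydrofuran ring is closed by 1,5-C–H insertion, the only mode within reach of the tether. Both new stereocentres are under catalyst control: the chiral carboxylate pocket selects the carbene face and one of the two enantiotopic benzylic hydrogens, and the compact transition state should place aryl and methyl cis, giving (2R,3S). The step needs insertion to win over 1,2-hydride shift from the carbene methyl group, over cyclopropanation of the allyl ether and over azine formation; the doubly activated hydridic C–H bond (alpha to oxygen and to an electron-rich arene), the low electrophilicity of a donor/donor carbene, low temperature and slow addition of the diazoalkane to the catalyst should secure this.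

Step 7
Reactants: 10 (2R,3S)-2-{3-methoxy-4-[(triisopropylsilyl)oxy]phenyl}-3-methyl-6-(prop-2-en-1-yloxy)-2,3-dihydro-1-benzofuran
Product: 11 (2R,3S)-2-{3-methoxy-4-[(triisopropylsilyl)oxy]phenyl}-3-methyl-5-(prop-2-en-1-yl)-2,3-dihydro-1-benzofuran-6-ol
Conditions: PhNEt2, 190 °C
Reagents that add atoms: none
Why: aromatic Claisen rearrangement ([3,3]-sigmatropic shift, then tautomerisation) should move the allyl group to C5, the open ortho position, and not to C7, which is flanked by two oxygens, and it frees the C6 phenol; the basic solvent protects the acid-labile cis benzylic ether from epimerisation.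

Step 8
Reactants: 11 (2R,3S)-2-{3-methoxy-4-[(triisopropylsilyl)oxy]phenyl}-3-methyl-5-(prop-2-en-1-yl)-2,3-dihydro-1-benzofuran-6-ol
Product: 12 (2R,3R,3aS)-3a-methoxy-2-{3-methoxy-4-[(triisopropylsilyl)oxy]phenyl}-3-methyl-5-(prop-2-en-1-yl)-3,3a-dihydro-1-benzofuran-6(2H)-one
Conditions: PhI(OAc)2, MeOH, 0 °C
Reagents that add atoms: methanol, CO
Why: oxidative dearomatization of the phenol by the hypervalent (trivalent) iodine reagent should put methanol on the para carbon C3a, on the face anti to the cis C3 methyl and C2 aryl groups of the fused dihydrofuran ring, which sets the quaternary stereocentre (3aS) as a para-quinol ether.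

Step 9
Reactants: 12 (2R,3R,3aS)-3a-methoxy-2-{3-methoxy-4-[(triisopropylsilyl)oxy]phenyl}-3-methyl-5-(prop-2-en-1-yl)-3,3a-dihydro-1-benzofuran-6(2H)-one
Product: 15 (4R)-5-hydroxy-4-[(2R)-1-(4-hydroxy-3-methoxyphenyl)propan-2-yl]-4-methoxy-2-(prop-2-en-1-yl)cyclohexa-2,5-dien-1-one, via phenol 13 (not isolated), via quinone methide 14 (not isolated)
Conditions: NaBH4, TBAF, THF–MeOH, −20 to 0 °C; then AcOH
Reagents that add atoms: none
Why: fluoride desilylation gives the phenoxide, which expels the vinylogous carboxylate by 1,6-elimination (E1cB) and so opens the temporary dihydrofuran ring as a para-quinone methide, and borohydride reduces the methide carbon irreversibly to CH2 (conjugate hydride reduction of a quinone methide) while the dienone is shielded as its enolate; the helper ArCH stereocentre disappears and the two remaining stereocentres are not touched.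

Step 10
Reactants: 15 (4R)-5-hydroxy-4-[(2R)-1-(4-hydroxy-3-methoxyphenyl)propan-2-yl]-4-methoxy-2-(prop-2-en-1-yl)cyclohexa-2,5-dien-1-one
Product: 16 (4R)-4-[(2R)-1-(4-hydroxy-3-methoxyphenyl)propan-2-yl]-4,5-dimethoxy-2-(prop-2-en-1-yl)cyclohexa-2,5-dien-1-one
Conditions: TMSCHN2, MeOH–toluene, 0 °C
Reagents that add atoms: (trimethylsilyl)diazomethane, C[Si](C)(C)C=[N+]=[N-]
Why: O-methylation of the vinylogous acid by the diazoalkane should go to the enol oxygen next to the quaternary carbon, where the enol proton is expected to reside (hydrogen-bonded to the neighbouring methoxy group, cross-conjugated dienone kept), while the much less acidic phenol is left alone.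

**Compound list**

1 | vanillin (4-hydroxy-3-methoxybenzaldehyde) | COc1cc(C=O)ccc1O | starting material
2 | 3-methoxy-4-[(triisopropylsilyl)oxy]benzaldehyde | COc1cc(C=O)ccc1O[Si](C(C)C)(C(C)C)C(C)C | intermediate
3 | {3-methoxy-4-[(triisopropylsilyl)oxy]phenyl}methanol | COc1cc(CO)ccc1O[Si](C(C)C)(C(C)C)C(C)C | intermediate
4 | 1-(2,4-dihydroxyphenyl)ethan-1-one | CC(=O)c1ccc(O)cc1O | starting material
5 | 3-bromoprop-1-ene (allyl bromide) | C=CCBr | starting material
6 | 1-[2-hydroxy-4-(prop-2-en-1-yloxy)phenyl]ethan-1-one | CC(=O)c1ccc(OCC=C)cc1O | intermediate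
7 | 1-[2-({3-methoxy-4-[(triisopropylsilyl)oxy]phenyl}methoxy)-4-(prop-2-en-1-yloxy)phenyl]ethan-1-one | CC(=O)c1ccc(OCC=C)cc1OCc1ccc(O[Si](C(C)C)(C(C)C)C(C)C)c(OC)c1 | intermediate
8 | (E)-hydrazone of ketone 7 | C/C(=N\N)c1ccc(OCC=C)cc1OCc1ccc(O[Si](C(C)C)(C(C)C)C(C)C)c(OC)c1 | intermediate
9 | 1-(1-diazoethyl)-2-({3-methoxy-4-[(triisopropylsilyl)oxy]phenyl}methoxy)-4-(prop-2-en-1-yloxy)benzene | CC(=[N+]=[N-])c1ccc(OCC=C)cc1OCc1ccc(O[Si](C(C)C)(C(C)C)C(C)C)c(OC)c1 | intermediate
10 | (2R,3S)-2-{3-methoxy-4-[(triisopropylsilyl)oxy]phenyl}-3-methyl-6-(prop-2-en-1-yloxy)-2,3-dihydro-1-benzofuran | C[C@H]1c2ccc(OCC=C)cc2O[C@H]1c3ccc(O[Si](C(C)C)(C(C)C)C(C)C)c(OC)c3 | intermediate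
11 | (2R,3S)-2-{3-methoxy-4-[(triisopropylsilyl)oxy]phenyl}-3-methyl-5-(prop-2-en-1-yl)-2,3-dihydro-1-benzofuran-6-ol | C[C@H]1c2cc(CC=C)c(O)cc2O[C@H]1c3ccc(O[Si](C(C)C)(C(C)C)C(C)C)c(OC)c3 | intermediate
12 | (2R,3R,3aS)-3a-methoxy-2-{3-methoxy-4-[(triisopropylsilyl)oxy]phenyl}-3-methyl-5-(prop-2-en-1-yl)-3,3a-dihydro-1-benzofuran-6(2H)-one | C[C@H]1[C@@]2(OC)C=C(CC=C)C(=O)C=C2O[C@H]1c3ccc(O[Si](C(C)C)(C(C)C)C(C)C)c(OC)c3 | intermediate
13 | (2R,3R,3aS)-2-(4-hydroxy-3-methoxyphenyl)-3a-methoxy-3-methyl-5-(prop-2-en-1-yl)-3,3a-dihydro-1-benzofuran-6(2H)-one (formed as its phenoxide) | C[C@H]1[C@@]2(OC)C=C(CC=C)C(=O)C=C2O[C@H]1c3ccc(O)c(OC)c3 | intermediate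
14 | (4R)-5-hydroxy-4-methoxy-4-[(2R)-1-(3-methoxy-4-oxocyclohexa-2,5-dien-1-ylidene)propan-2-yl]-2-(prop-2-en-1-yl)cyclohexa-2,5-dien-1-one (quinone methide, formed as its enolate) | C=CCC1=C[C@](OC)([C@H](C)C=C2C=CC(=O)C(OC)=C2)C(O)=CC1=O | intermediate
15 | (4R)-5-hydroxy-4-[(2R)-1-(4-hydroxy-3-methoxyphenyl)propan-2-yl]-4-methoxy-2-(prop-2-en-1-yl)cyclohexa-2,5-dien-1-one | C=CCC1=C[C@](OC)([C@H](C)Cc2ccc(O)c(OC)c2)C(O)=CC1=O | intermediate
16 | (4R)-4-[(2R)-1-(4-hydroxy-3-methoxyphenyl)propan-2-yl]-4,5-dimethoxy-2-(prop-2-en-1-yl)cyclohexa-2,5-dien-1-one | C=CCC1=C[C@](OC)([C@H](C)Cc2ccc(O)c(OC)c2)C(OC)=CC1=O | target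

**Count and risks**

Total step count: 10. Longest linear sequence: 9 steps (steps 1, 2, 4, 5, 6, 7, 8, 9, 10).

Step 6. What may go wrong: 1,2-hydride migration from the methyl group within the rhodium carbene (collapse to an alkene) or azine formation outruns C–H insertion, or the cis and enantiofacial selectivity is eroded.

Step 9. What may go wrong: the quinone methide is re-closed through carbon (intramolecular C-alkylation by the diketonate to a bicyclo[3.2.1]octane), or hydride attacks the dienone carbonyl, before the methide is reduced. Fallback, setting out from 10 and coming back at 16: the benzylic C–O bond is cut at the aromatic stage, at the price of losing the cyclic stereocontrol. Ionic hydrogenolysis of 10 (Et3SiH, CF3CO2H, CH2Cl2, −20 °C) should give 2-[(2R)-1-{3-methoxy-4-[(triisopropylsilyl)oxy]phenyl}propan-2-yl]-5-(prop-2-en-1-yloxy)phenol F1. MeI and K2CO3 in acetone give 2-methoxy-1-[(2R)-1-{3-methoxy-4-[(triisopropylsilyl)oxy]phenyl}propan-2-yl]-4-(prop-2-en-1-yloxy)benzene F2, with no regiochemical choice. Claisen rearrangement (PhNEt2, 190 °C) gives 5-methoxy-4-[(2R)-1-{3-methoxy-4-[(triisopropylsilyl)oxy]phenyl}propan-2-yl]-2-(prop-2-en-1-yl)phenol F3. PhI(OAc)2 in MeOH gives (4R)-4,5-dimethoxy-4-[(2R)-1-{3-methoxy-4-[(triisopropylsilyl)oxy]phenyl}propan-2-yl]-2-(prop-2-en-1-yl)cyclohexa-2,5-dien-1-one F4 together with its C4 epimer, to be separated by chromatography. TBAF in THF then gives 16.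

Step 10. What may go wrong: methylation at the enol oxygen remote from the quaternary carbon (wrong regiochemistry, giving the linear 2,4-dienone), or additional methylation of the phenol. Fallback, setting out from 15 and coming back at 16: the regiochemistry is put under steric control by silylating first and methylating second. TIPSOTf and Et3N in CH2Cl2 should silylate the phenol and the less hindered enol oxygen to give (6R)-6-methoxy-6-[(2R)-1-{3-methoxy-4-[(triisopropylsilyl)oxy]phenyl}propan-2-yl]-4-(prop-2-en-1-yl)-3-[(triisopropylsilyl)oxy]cyclohexa-2,4-dien-1-one F5. Me3OBF4 with 2,6-di-tert-butylpyridine then methylates the remaining carbonyl oxygen, next to the quaternary carbon, to give the O-methylated 1-methoxy-3-silyloxy allyl cation tetrafluoroborate F6, which is not isolated. TBAF removes both silyl groups and leaves 16.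

**Further compounds**

F1 | step 9 | 2-[(2R)-1-{3-methoxy-4-[(triisopropylsilyl)oxy]phenyl}propan-2-yl]-5-(prop-2-en-1-yloxy)phenol | C[C@H](Cc1ccc(O[Si](C(C)C)(C(C)C)C(C)C)c(OC)c1)c1ccc(OCC=C)cc1O
F2 | step 9 | 2-methoxy-1-[(2R)-1-{3-methoxy-4-[(triisopropylsilyl)oxy]phenyl}propan-2-yl]-4-(prop-2-en-1-yloxy)benzene | C[C@H](Cc1ccc(O[Si](C(C)C)(C(C)C)C(C)C)c(OC)c1)c1ccc(OCC=C)cc1OC
F3 | step 9 | 5-methoxy-4-[(2R)-1-{3-methoxy-4-[(triisopropylsilyl)oxy]phenyl}propan-2-yl]-2-(prop-2-en-1-yl)phenol | C[C@H](Cc1ccc(O[Si](C(C)C)(C(C)C)C(C)C)c(OC)c1)c1cc(CC=C)c(O)cc1OC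
F4 | step 9 | (4R)-4,5-dimethoxy-4-[(2R)-1-{3-methoxy-4-[(triisopropylsilyl)oxy]phenyl}propan-2-yl]-2-(prop-2-en-1-yl)cyclohexa-2,5-dien-1-one | C=CCC1=C[C@](OC)([C@H](C)Cc2ccc(O[Si](C(C)C)(C(C)C)C(C)C)c(OC)c2)C(OC)=CC1=O
F5 | step 10 | (6R)-6-methoxy-6-[(2R)-1-{3-methoxy-4-[(triisopropylsilyl)oxy]phenyl}propan-2-yl]-4-(prop-2-en-1-yl)-3-[(triisopropylsilyl)oxy]cyclohexa-2,4-dien-1-one | C=CCC1=C[C@](OC)([C@H](C)Cc2ccc(O[Si](C(C)C)(C(C)C)C(C)C)c(OC)c2)C(=O)C=C1O[Si](C(C)C)(C(C)C)C(C)C
F6 | step 10 | O-methylated oxocarbenium tetrafluoroborate of F5 (1-methoxy-3-silyloxy allyl cation) | C=CCC1=C[C@](OC)([C@H](C)Cc2ccc(O[Si](C(C)C)(C(C)C)C(C)C)c(OC)c2)C(=[O+]C)C=C1O[Si](C(C)C)(C(C)C)C(C)C.F[B-](F)(F)F
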